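**Retrosynthetic overview**

1. Feature: ring B of flavone 2 (C1'–C6') carries the chromone C2 on C1', C8 of flavone 1 on C2' and OMe on C4' (para to C1'). With oxygen on C1' this is a 2-aryl-4-methoxyphenol, the product pattern of an alkenylcarbene–alkyne–CO benzannulation.
2. Target 21 ⇒ tetrabenzyl ether 20 (BCl3) ⇒ 1,3-diketone 19 (cyclodehydration closes ring C of flavone 2) ⇒ methyl ester 17 + acetophenone 2 (Claisen) ⇒ triflate 16 ⇒ phenol 15.
3. Key disconnection: 15 ⇒ 8-ethynylflavone 9 + (CO)5Cr=C(OMe)CH=CH2 13; C3'–C4', C1'–C2' and C1'–C6' form together and ring B of flavone 2 grows on the alkyne, so no hindered aryl–aryl coupling is needed.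
4. 9 ⇒ 8-iodoflavone 6 (Sonogashira) ⇒ flavone 5 ⇒ chalcone 4 ⇒ acetophenone 2 + 4-methoxybenzaldehyde 3; 2 (from phloroacetophenone 1) is used twice.
5. Ring order: ring C of flavone 1 (step 3), ring B of flavone 2 (step 8), ring C of flavone 2 (step 12); both rings A are bought.

Key step: step 8

Remark: flavone 1 is the 4'-methoxyflavone joined through C8 and flavone 2 is the flavone joined through C2' of its ring B. The C8–C2' axis has three ortho substituents and the target is drawn without an axial descriptor, so the axis is not controlled and the racemate is made.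

**Route**

Step 1
Reactants: 1 2',4',6'-trihydroxyacetophenone
Product: 2 1-[2,4-bis(benzyloxy)-6-hydroxyphenyl]ethan-1-one
Conditions: BnBr (2.1 equiv), K2CO3, DMF, 0 °C → rt
Reagents that add atoms: benzyl bromide, BrCc1ccccc1
Why: Williamson etherification; the hydroxyl hydrogen-bonded to the acetyl carbonyl is the least nucleophilic and should stay free when two equivalents of benzyl bromide are used.

Step 2
Reactants: 2 1-[2,4-bis(benzyloxy)-6-hydroxyphenyl]ethan-1-one; 3 4-methoxybenzaldehyde
Product: 4 (E)-1-[2,4-bis(benzyloxy)-6-hydroxyphenyl]-3-(4-methoxyphenyl)prop-2-en-1-one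
Conditions: KOH, EtOH–H2O, rt
Reagents that add atoms: none
Why: Claisen–Schmidt condensation of the methyl ketone with a non-enolisable aldehyde; reversible aldol addition and E1cB dehydration should give the E-alkene as the thermodynamic geometry.

Step 3
Reactants: 4 (E)-1-[2,4-bis(benzyloxy)-6-hydroxyphenyl]-3-(4-methoxyphenyl)prop-2-en-1-one
Product: 5 5,7-bis(benzyloxy)-2-(4-methoxyphenyl)-4H-chromen-4-one
Conditions: I2 (10 mol %), DMSO, 130 °C
Reagents that add atoms: none
Why: Iodine-catalysed oxidative cyclisation of a 2'-hydroxychalcone (oxa-Michael closure of ring C, α-iodination, loss of HI), with dimethyl sulfoxide as the terminal oxidant that returns iodide to iodine.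

Step 4
Reactants: 5 5,7-bis(benzyloxy)-2-(4-methoxyphenyl)-4H-chromen-4-one
Product: 6 5,7-bis(benzyloxy)-8-iodo-2-(4-methoxyphenyl)-4H-chromen-4-one
Conditions: N-iodosuccinimide (1.1 equiv), DMF, rt → 50 °C, dark
Reagents that add atoms: N-iodosuccinimide, O=C1CCC(=O)N1I
Why: Electrophilic aromatic iodination; in 5,7-dialkoxyflavones C8 (ortho to the 7-alkoxy group, para to the 5-alkoxy group, flanked only by O1) should react in preference to C6, which lies between two benzyloxy groups.

Step 5
Reactants: 6 5,7-bis(benzyloxy)-8-iodo-2-(4-methoxyphenyl)-4H-chromen-4-one; 7 ethynyltrimethylsilane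
Product: 8 5,7-bis(benzyloxy)-2-(4-methoxyphenyl)-8-[(trimethylsilyl)ethynyl]-4H-chromen-4-one
Conditions: PdCl2(PPh3)2 (5 mol %), CuI (10 mol %), Et3N, DMF, 70 °C
Reagents that add atoms: none
Why: Sonogashira coupling (oxidative addition of zerovalent palladium into the C8–I bond, transmetalation from the copper acetylide, reductive elimination); the silyl cap prevents a second arylation and alkyne homocoupling.

Step 6
Reactants: 8 5,7-bis(benzyloxy)-2-(4-methoxyphenyl)-8-[(trimethylsilyl)ethynyl]-4H-chromen-4-one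
Product: 9 5,7-bis(benzyloxy)-8-ethynyl-2-(4-methoxyphenyl)-4H-chromen-4-one
Conditions: K2CO3 (0.2 equiv), MeOH–THF, rt
Reagents that add atoms: none
Why: Protodesilylation of the alkynylsilane by catalytic methoxide; the 2-aryl pyranone ring should tolerate carbonate in methanol at room temperature.

Step 7
Reactants: 10 chromium hexacarbonyl, Cr(CO)6; 11 vinylmagnesium bromide
Product: 13 pentacarbonyl(1-methoxyprop-2-enylidene)chromium, via bromomagnesium acylchromate 12 (not isolated)
Conditions: THF, 0 °C → rt; then Me3OBF4, CH2Cl2–H2O, 0 °C; cold filtration (SiO2, pentane, Ar), used at once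
Reagents that add atoms: trimethyloxonium tetrafluoroborate, C[O+](C)C.F[B-](F)(F)F
Why: Fischer carbene synthesis, in which the vinyl nucleophile adds to a CO ligand and the acylchromate oxygen is methylated by the oxonium salt; slow addition of the Grignard reagent to excess Cr(CO)6 limits conjugate addition to the acylate, and immediate use limits polymerisation.

Step 8
Reactants: 9 5,7-bis(benzyloxy)-8-ethynyl-2-(4-methoxyphenyl)-4H-chromen-4-one; 13 pentacarbonyl(1-methoxyprop-2-enylidene)chromium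
Product: 15 5,7-bis(benzyloxy)-8-(2-hydroxy-5-methoxyphenyl)-2-(4-methoxyphenyl)-4H-chromen-4-one, via tricarbonylchromium arene complex 14 (not isolated)
Conditions: 13 (2 equiv, two portions), degassed THF, 50 °C, Ar; then air, daylight, rt
Reagents that add atoms: none
Why: Dötz benzannulation: loss of one CO from 13 lets the alkyne insert into the Cr=C bond with its unsubstituted carbon bonding to the carbene carbon (C3'–C4') and the flavonyl-bearing carbon staying on chromium, a CO ligand inserts (C1'–C2') to give a chromium-bound dienylketene, six-electron electrocyclisation joins the ketene carbon to the vinyl terminus (C1'–C6'), and tautomerisation gives the phenol as its Cr(CO)3 complex 14, which air and light should convert to 15. The closest known reaction type is the benzannulation of alkenyl(methoxy)carbene pentacarbonylchromium complexes with terminal arylalkynes to 2-aryl-4-methoxyphenols. The one ring closed is ring B of flavone 2, a six-membered carbocycle built from the carbene carbon, two vinyl carbons, two alkyne carbons and one CO, and it closes by disrotatory 6π electrocyclisation of the dienylketene. No stereocentre is formed and the C8–C2' axis is left uncontrolled. The selectivity needed is the regiochemistry of alkyne insertion, which the steric gap between H and the 2,6-disubstituted flavon-8-yl group should secure by placing the large group next to the CO-derived carbon, while an alkenyl carbene in THF favours phenol formation over five-membered-ring products. Excess freshly made 13 added in portions offsets its tendency to polymerise, and the non-oxidising release (air rather than ceric salts) should keep the 4-methoxyphenol from going on to the quinone.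

Step 9
Reactants: 15 5,7-bis(benzyloxy)-8-(2-hydroxy-5-methoxyphenyl)-2-(4-methoxyphenyl)-4H-chromen-4-one
Product: 16 2-[5,7-bis(benzyloxy)-2-(4-methoxyphenyl)-4-oxo-4H-chromen-8-yl]-4-methoxyphenyl trifluoromethanesulfonate
Conditions: PhNTf2 (1.3 equiv), Et3N, DMAP (cat.), CH2Cl2, rt
Reagents that add atoms: N-phenylbis(trifluoromethanesulfonimide), O=S(=O)(N(c1ccccc1)S(=O)(=O)C(F)(F)F)C(F)(F)F
Why: O-sulfonylation of the phenol with the mild triflyl donor PhNTf2, chosen because Tf2O would also attack the pyranone carbonyl.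

Step 10
Reactants: 16 2-[5,7-bis(benzyloxy)-2-(4-methoxyphenyl)-4-oxo-4H-chromen-8-yl]-4-methoxyphenyl trifluoromethanesulfonate
Product: 17 methyl 2-[5,7-bis(benzyloxy)-2-(4-methoxyphenyl)-4-oxo-4H-chromen-8-yl]-4-methoxybenzoate
Conditions: Pd(OAc)2 (10 mol %), 1,3-bis(diphenylphosphino)propane (10 mol %), CO (1 atm), MeOH, Et3N, DMSO, 70 °C
Reagents that add atoms: carbon monoxide, [C-]#[O+]; methanol, CO
Why: Palladium-catalysed methoxycarbonylation of an aryl triflate (oxidative addition, CO insertion, methanolysis of the acylpalladium), a reaction type that works on ortho-aryl-substituted triflates with a chelating diphosphine in DMSO.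

Step 11
Reactants: 17 methyl 2-[5,7-bis(benzyloxy)-2-(4-methoxyphenyl)-4-oxo-4H-chromen-8-yl]-4-methoxybenzoate; 2 1-[2,4-bis(benzyloxy)-6-hydroxyphenyl]ethan-1-one
Product: 19 1-[2,4-bis(benzyloxy)-6-hydroxyphenyl]-3-{2-[5,7-bis(benzyloxy)-2-(4-methoxyphenyl)-4-oxo-4H-chromen-8-yl]-4-methoxyphenyl}propane-1,3-dione, via dilithium enolate phenolate of the acetophenone 18 (not isolated)
Conditions: 2 (2 equiv), LiN(SiMe3)2 (6 equiv), THF, −78 → −10 °C; then 17, −78 °C → rt; 1 M HCl
Reagents that add atoms: none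
Why: Crossed Claisen condensation; the ketone is converted fully to its dianion before the non-enolisable ester is added, and the third equivalent of base per ketone drives the equilibrium by deprotonating the 1,3-diketone.

Step 12
Reactants: 19 1-[2,4-bis(benzyloxy)-6-hydroxyphenyl]-3-{2-[5,7-bis(benzyloxy)-2-(4-methoxyphenyl)-4-oxo-4H-chromen-8-yl]-4-methoxyphenyl}propane-1,3-dione
Product: 20 5,7-bis(benzyloxy)-8-{2-[5,7-bis(benzyloxy)-4-oxo-4H-chromen-2-yl]-5-methoxyphenyl}-2-(4-methoxyphenyl)-4H-chromen-4-one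
Conditions: p-TsOH·H2O (0.3 equiv), toluene, 100 °C
Reagents that add atoms: none
Why: Acid-catalysed cyclodehydration of a 1-(2-hydroxyaryl)-1,3-diketone (6-exo-trig hemiketal formation at the ring B carbonyl, then loss of water), which closes ring C of flavone 2.

Step 13
Reactants: 20 5,7-bis(benzyloxy)-8-{2-[5,7-bis(benzyloxy)-4-oxo-4H-chromen-2-yl]-5-methoxyphenyl}-2-(4-methoxyphenyl)-4H-chromen-4-one
Product: 21 5,7-dihydroxy-8-[2-(5,7-dihydroxy-4-oxo-4H-chromen-2-yl)-5-methoxyphenyl]-2-(4-methoxyphenyl)-4H-chromen-4-one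
Conditions: BCl3 (12 equiv), C6HMe5 (12 equiv), CH2Cl2, −78 → −40 °C; then MeOH–H2O
Reagents that add atoms: none
Why: Lewis-acid debenzylation with a cation scavenger; at low temperature BCl3 should cleave all four aryl benzyl ethers, while the two 4'-methoxy groups, which are not peri to a carbonyl, should remain.

**Compound list**

1 | 2',4',6'-trihydroxyacetophenone | CC(=O)c1c(O)cc(O)cc1O | starting material
2 | 1-[2,4-bis(benzyloxy)-6-hydroxyphenyl]ethan-1-one | CC(=O)c1c(O)cc(OCc2ccccc2)cc1OCc1ccccc1 | intermediate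
3 | 4-methoxybenzaldehyde | COc1ccc(C=O)cc1 | starting material
4 | (E)-1-[2,4-bis(benzyloxy)-6-hydroxyphenyl]-3-(4-methoxyphenyl)prop-2-en-1-one | COc1ccc(/C=C/C(=O)c2c(O)cc(OCc3ccccc3)cc2OCc2ccccc2)cc1 | intermediate
5 | 5,7-bis(benzyloxy)-2-(4-methoxyphenyl)-4H-chromen-4-one | COc1ccc(-c2cc(=O)c3c(OCc4ccccc4)cc(OCc4ccccc4)cc3o2)cc1 | intermediate
6 | 5,7-bis(benzyloxy)-8-iodo-2-(4-methoxyphenyl)-4H-chromen-4-one | COc1ccc(-c2cc(=O)c3c(OCc4ccccc4)cc(OCc4ccccc4)c(I)c3o2)cc1 | intermediate
7 | ethynyltrimethylsilane | C#C[Si](C)(C)C | starting material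
8 | 5,7-bis(benzyloxy)-2-(4-methoxyphenyl)-8-[(trimethylsilyl)ethynyl]-4H-chromen-4-one | COc1ccc(-c2cc(=O)c3c(OCc4ccccc4)cc(OCc4ccccc4)c(C#C[Si](C)(C)C)c3o2)cc1 | intermediate
9 | 5,7-bis(benzyloxy)-8-ethynyl-2-(4-methoxyphenyl)-4H-chromen-4-one | C#Cc1c(OCc2ccccc2)cc(OCc2ccccc2)c2c(=O)cc(-c3ccc(OC)cc3)oc12 | intermediate
10 | chromium hexacarbonyl, Cr(CO)6 | O=C=[Cr](=C=O)(=C=O)(=C=O)(=C=O)=C=O | starting material
11 | vinylmagnesium bromide | C=C[Mg]Br | starting material
12 | bromomagnesium pentacarbonyl(prop-2-enoyl)chromate, drawn in its O-magnesio carbene form | C=CC(O[Mg]Br)=[Cr](=C=O)(=C=O)(=C=O)(=C=O)=C=O | intermediate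
13 | pentacarbonyl(1-methoxyprop-2-enylidene)chromium | COC(C=C)=[Cr](=C=O)(=C=O)(=C=O)(=C=O)=C=O | intermediate
14 | tricarbonylchromium η6-complex of phenol 15, chromium on the new hydroxy-methoxy-benzene ring, Cr(CO)3 written as a separate fragment | COc1ccc(O)c(-c2c(OCc3ccccc3)cc(OCc3ccccc3)c3c(=O)cc(-c4ccc(OC)cc4)oc23)c1.O=C=[Cr](=C=O)=C=O | intermediate
15 | 5,7-bis(benzyloxy)-8-(2-hydroxy-5-methoxyphenyl)-2-(4-methoxyphenyl)-4H-chromen-4-one | COc1ccc(O)c(-c2c(OCc3ccccc3)cc(OCc3ccccc3)c3c(=O)cc(-c4ccc(OC)cc4)oc23)c1 | intermediate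
16 | 2-[5,7-bis(benzyloxy)-2-(4-methoxyphenyl)-4-oxo-4H-chromen-8-yl]-4-methoxyphenyl trifluoromethanesulfonate | COc1ccc(OS(=O)(=O)C(F)(F)F)c(-c2c(OCc3ccccc3)cc(OCc3ccccc3)c3c(=O)cc(-c4ccc(OC)cc4)oc23)c1 | intermediate
17 | methyl 2-[5,7-bis(benzyloxy)-2-(4-methoxyphenyl)-4-oxo-4H-chromen-8-yl]-4-methoxybenzoate | COC(=O)c1ccc(OC)cc1-c1c(OCc2ccccc2)cc(OCc2ccccc2)c2c(=O)cc(-c3ccc(OC)cc3)oc12 | intermediate
18 | dilithium enolate phenolate of acetophenone 2 | [Li]OC(=C)c1c(O[Li])cc(OCc2ccccc2)cc1OCc1ccccc1 | intermediate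
19 | 1-[2,4-bis(benzyloxy)-6-hydroxyphenyl]-3-{2-[5,7-bis(benzyloxy)-2-(4-methoxyphenyl)-4-oxo-4H-chromen-8-yl]-4-methoxyphenyl}propane-1,3-dione | COc1ccc(C(=O)CC(=O)c2c(O)cc(OCc3ccccc3)cc2OCc2ccccc2)c(-c2c(OCc3ccccc3)cc(OCc3ccccc3)c3c(=O)cc(-c4ccc(OC)cc4)oc23)c1 | intermediate
20 | 5,7-bis(benzyloxy)-8-{2-[5,7-bis(benzyloxy)-4-oxo-4H-chromen-2-yl]-5-methoxyphenyl}-2-(4-methoxyphenyl)-4H-chromen-4-one | COc1ccc(-c2cc(=O)c3c(OCc4ccccc4)cc(OCc4ccccc4)c(-c4cc(OC)ccc4-c4cc(=O)c5c(OCc6ccccc6)cc(OCc6ccccc6)cc5o4)c3o2)cc1 | intermediate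
21 | 5,7-dihydroxy-8-[2-(5,7-dihydroxy-4-oxo-4H-chromen-2-yl)-5-methoxyphenyl]-2-(4-methoxyphenyl)-4H-chromen-4-one (CNP0394081.0) | COc1ccc(-c2cc(=O)c3c(O)cc(O)c(-c4cc(OC)ccc4-c4cc(=O)c5c(O)cc(O)cc5o4)c3o2)cc1 | target

**Step count and risks**

Total step count: 13. Longest linear sequence: 12 steps (steps 1–6 and 8–13); step 7 is the one-step carbene branch.

Steps most likely to fail:

Step 8 (key step). What may go wrong: the unsubstituted vinylcarbene complex polymerises or decomposes faster than the hindered, di-ortho-substituted arylalkyne inserts, so that little benzannulation takes place. Fallback (aryl–aryl cross-coupling in place of ring growth): it sets out from iodide 6. Suzuki–Miyaura coupling with commercial (2-hydroxy-5-methoxyphenyl)boronic acid (COc1ccc(O)c(B(O)O)c1) under conditions for hindered partners (Pd(OAc)2, 2-dicyclohexylphosphino-2',6'-dimethoxybiphenyl, K3PO4, toluene–H2O, 90 °C) should give phenol 15 directly, where it comes back to the route. No new compound is made on the way.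

Step 11. What may go wrong: the enolate fails to acylate at the ortho-blocked ester carbonyl and instead adds to C2 of ring C of flavone 1 (conjugate addition and ring opening), or simple proton transfer returns the ketone. Fallback (intramolecular acyl transfer in place of the intermolecular condensation): it sets out from ester 17. Saponification (LiOH, THF–MeOH–H2O, 40 °C; then dilute HCl) should give 2-[5,7-bis(benzyloxy)-2-(4-methoxyphenyl)-4-oxo-4H-chromen-8-yl]-4-methoxybenzoic acid F1. Esterification with the phenol of 2 (dicyclohexylcarbodiimide, DMAP, CH2Cl2) should give 2-acetyl-3,5-bis(benzyloxy)phenyl 2-[5,7-bis(benzyloxy)-2-(4-methoxyphenyl)-4-oxo-4H-chromen-8-yl]-4-methoxybenzoate F2. Baker–Venkataraman rearrangement (KOH, pyridine, 50 °C) then moves the aroyl group from oxygen to the acetyl carbon and comes back to the route at diketone 19.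

Step 10. What may go wrong: oxidative addition of CO-saturated zerovalent palladium into the electron-rich, ortho-blocked aryl triflate is slow, so that S–O cleavage back to the phenol or reduction of the C–O bond overtakes carbonylation. Fallback (one-carbon handle by vinylation and oxidative cleavage, then the chalcone route used for flavone 1): it sets out from triflate 16.
- Stille coupling with Bu3SnCH=CH2 (Pd(PPh3)4, LiCl, dioxane, 100 °C) should give 5,7-bis(benzyloxy)-8-(2-ethenyl-5-methoxyphenyl)-2-(4-methoxyphenyl)-4H-chromen-4-one F3.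
- Lemieux–Johnson cleavage (OsO4 cat., NaIO4, 2,6-lutidine, dioxane–H2O) should give 2-[5,7-bis(benzyloxy)-2-(4-methoxyphenyl)-4-oxo-4H-chromen-8-yl]-4-methoxybenzaldehyde F4.
- Claisen–Schmidt condensation with 2 (KOH, EtOH, rt) should give (E)-1-[2,4-bis(benzyloxy)-6-hydroxyphenyl]-3-{2-[5,7-bis(benzyloxy)-2-(4-methoxyphenyl)-4-oxo-4H-chromen-8-yl]-4-methoxyphenyl}prop-2-en-1-one F5.
- Oxidative cyclisation (I2 cat., DMSO, 130 °C) comes back to the route at 20, passing by steps 10–12.

**Further compounds**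

F0 | step 8 | none | none
F1 | step 11 | 2-[5,7-bis(benzyloxy)-2-(4-methoxyphenyl)-4-oxo-4H-chromen-8-yl]-4-methoxybenzoic acid | COc1ccc(C(=O)O)c(-c2c(OCc3ccccc3)cc(OCc3ccccc3)c3c(=O)cc(-c4ccc(OC)cc4)oc23)c1
F2 | step 11 | 2-acetyl-3,5-bis(benzyloxy)phenyl 2-[5,7-bis(benzyloxy)-2-(4-methoxyphenyl)-4-oxo-4H-chromen-8-yl]-4-methoxybenzoate | COc1ccc(C(=O)Oc2cc(OCc3ccccc3)cc(OCc3ccccc3)c2C(C)=O)c(-c2c(OCc3ccccc3)cc(OCc3ccccc3)c3c(=O)cc(-c4ccc(OC)cc4)oc23)c1
F3 | step 10 | 5,7-bis(benzyloxy)-8-(2-ethenyl-5-methoxyphenyl)-2-(4-methoxyphenyl)-4H-chromen-4-one | C=Cc1ccc(OC)cc1-c1c(OCc2ccccc2)cc(OCc2ccccc2)c2c(=O)cc(-c3ccc(OC)cc3)oc12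
F4 | step 10 | 2-[5,7-bis(benzyloxy)-2-(4-methoxyphenyl)-4-oxo-4H-chromen-8-yl]-4-methoxybenzaldehyde | O=Cc1ccc(OC)cc1-c1c(OCc2ccccc2)cc(OCc2ccccc2)c2c(=O)cc(-c3ccc(OC)cc3)oc12
F5 | step 10 | (E)-1-[2,4-bis(benzyloxy)-6-hydroxyphenyl]-3-{2-[5,7-bis(benzyloxy)-2-(4-methoxyphenyl)-4-oxo-4H-chromen-8-yl]-4-methoxyphenyl}prop-2-en-1-one | COc1ccc(/C=C/C(=O)c2c(O)cc(OCc3ccccc3)cc2OCc2ccccc2)c(-c2c(OCc3ccccc3)cc(OCc3ccccc3)c3c(=O)cc(-c4ccc(OC)cc4)oc23)c1
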